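**Retrosynthetic overview**

- Feature: ring A (C4a, C5, C6, C7, C8, C8a) is a 1,2,4,5-tetrasubstituted resorcinol, with O on C7 and C8a, C on C4a (to C4) and C6 (to the side chain), and H on C5 and C8. This is the pattern a vinylketene plus an alkoxyacetylene delivers.
- 48 ⇐ 47 ⇐ 46 (desilylation, hydrogenolysis) ⇐ α-diazo enone 41 by a photo-Wolff / ketene–ynol ether [2+2] / 4π / 6π cascade that forms C4a–C5, C4a–C8a, C7–C8 and C6–C7.
- 41 ⇐ enone 38 (diazo transfer) ⇐ HWE union (C5=C6) of ethynyl ether keto phosphonate 23 with aldehyde 37.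
- 23 ⇐ Evans allylation (sets C3), with the ethynyl ether carried as a dichlorovinyl ether from trichloroethylene and unmasked last. 37 ⇐ Evans syn-aldol (sets both side-chain centres).
- Ring order: the three benzene rings B, D and E are bought. The pyran ring closes first and ring A second, both inside step 21.

Key step: step 21

Remark: the side-chain aryl and hydroxyl groups are syn, so an Evans syn-aldol sets them directly. The side-chain hydroxyl is carried as a TBS ether, so one desilylation precedes the final hydrogenolysis.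

**Route**

Step 1
Reactants: 1 2-hydroxy-3,4-dimethoxybenzaldehyde; 2 benzyl bromide
Product: 3 2-(benzyloxy)-3,4-dimethoxybenzaldehyde
Conditions: K2CO3, DMF, 60 °C
Reagents that add atoms: benzyl bromide, BrCc1ccccc1
Why: Williamson etherification of the phenol should proceed cleanly in DMF and gives a benzyl ether that lasts until the final hydrogenolysis.

Step 2
Reactants: 3 2-(benzyloxy)-3,4-dimethoxybenzaldehyde; 4 p-toluenesulfonylmethyl isocyanide
Product: 6 2-[2-(benzyloxy)-3,4-dimethoxyphenyl]acetonitrile, via N-(1-tosylalkenyl)formamide 5 (not isolated)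
Conditions: t-BuOK, DME, −40 °C; then MeOH, reflux
Reagents that add atoms: p-toluenesulfonylmethyl isocyanide, Cc1ccc(cc1)S(=O)(=O)C[N+]#[C-]
Why: van Leusen reductive cyanation: the TosMIC anion adds to the aldehyde, the oxazoline opens to formamide 5, and methanolysis with loss of sulfinate should give the one-carbon-homologated nitrile.

Step 3
Reactants: 6 2-[2-(benzyloxy)-3,4-dimethoxyphenyl]acetonitrile
Product: 7 2-[2-(benzyloxy)-3,4-dimethoxyphenyl]acetic acid
Conditions: KOH, EtOH/H2O, reflux; then aq HCl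
Reagents that add atoms: water, O; potassium hydroxide, [K+].[OH-]
Why: alkaline nitrile hydrolysis should give the arylacetic acid, the aryl benzyl and methyl ethers being inert to hydroxide.

Step 4
Reactants: 7 2-[2-(benzyloxy)-3,4-dimethoxyphenyl]acetic acid; 8 (R)-4-benzyl-1,3-oxazolidin-2-one
Product: 10 (4R)-4-benzyl-3-{[2-(benzyloxy)-3,4-dimethoxyphenyl]acetyl}-1,3-oxazolidin-2-one, via mixed pivalic anhydride 9 (not isolated)
Conditions: PivCl, Et3N, THF, −20 °C; then 8, LiCl, rt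
Reagents that add atoms: (R)-4-benzyl-1,3-oxazolidin-2-one, O=C1N[C@H](Cc2ccccc2)CO1
Why: N-acylation of the oxazolidinone through the mixed anhydride (LiCl/Et3N variant) avoids strong base on the enolisable arylacetyl unit.

Step 5
Reactants: 10 (4R)-4-benzyl-3-{[2-(benzyloxy)-3,4-dimethoxyphenyl]acetyl}-1,3-oxazolidin-2-one; 11 allyl iodide
Product: 13 (4R)-4-benzyl-3-{(2R)-2-[2-(benzyloxy)-3,4-dimethoxyphenyl]pent-4-enoyl}-1,3-oxazolidin-2-one, via sodium Z-enolate 12 (not isolated)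
Conditions: NaHMDS, THF, −78 °C; then allyl iodide, −78 → −45 °C
Reagents that add atoms: allyl iodide, C=CCI
Why: Evans asymmetric alkylation: the chelated Z-enolate should be allylated on the face opposite the 4-benzyl group of the (R)-auxiliary, which sets the future C3 as R.

Step 6
Reactants: 13 (4R)-4-benzyl-3-{(2R)-2-[2-(benzyloxy)-3,4-dimethoxyphenyl]pent-4-enoyl}-1,3-oxazolidin-2-one
Product: 14 (2R)-2-[2-(benzyloxy)-3,4-dimethoxyphenyl]pent-4-en-1-ol
Conditions: LiBH4, MeOH (1 equiv), THF, 0 °C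
Reagents that add atoms: none
Why: reductive cleavage of the N-acyl oxazolidinone with LiBH4 should give the primary alcohol without enolisation of the α-aryl centre and without touching the alkene.

Step 7
Reactants: 14 (2R)-2-[2-(benzyloxy)-3,4-dimethoxyphenyl]pent-4-en-1-ol; 15 trichloroethylene
Product: 16 2-(benzyloxy)-1-[(2R)-1-{[(E)-1,2-dichloroethenyl]oxy}pent-4-en-2-yl]-3,4-dimethoxybenzene
Conditions: KH, THF, 0 °C → rt
Reagents that add atoms: trichloroethylene, ClC=C(Cl)Cl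
Why: dichlorovinyl ether formation from an alkoxide and trichloroethylene: base generates dichloroacetylene in the flask and the potassium alkoxide adds anti, giving an E-1,2-dichlorovinyl ether that serves as a base- and oxidant-stable masked ethynyl ether.

Step 8
Reactants: 16 2-(benzyloxy)-1-[(2R)-1-{[(E)-1,2-dichloroethenyl]oxy}pent-4-en-2-yl]-3,4-dimethoxybenzene
Product: 18 (4R)-4-[2-(benzyloxy)-3,4-dimethoxyphenyl]-5-{[(E)-1,2-dichloroethenyl]oxy}pentan-1-ol, via B-alkyl-9-BBN adduct 17 (not isolated)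
Conditions: 9-BBN, THF, 0 °C → rt; then NaOH, H2O2, 0 °C
Reagents that add atoms: hydrogen peroxide, OO
Why: anti-Markovnikov hydroboration–oxidation should take only the monosubstituted alkene, the chlorinated trisubstituted enol ether being too hindered and electron-poor for 9-BBN.

Step 9
Reactants: 18 (4R)-4-[2-(benzyloxy)-3,4-dimethoxyphenyl]-5-{[(E)-1,2-dichloroethenyl]oxy}pentan-1-ol
Product: 19 (4R)-4-[2-(benzyloxy)-3,4-dimethoxyphenyl]-5-{[(E)-1,2-dichloroethenyl]oxy}pentanal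
Conditions: Dess–Martin periodinane, NaHCO3, CH2Cl2, 0 °C → rt
Reagents that add atoms: none
Why: buffered Dess–Martin oxidation should stop at the aldehyde and leave the dichlorovinyl ether intact.

Step 10
Reactants: 19 (4R)-4-[2-(benzyloxy)-3,4-dimethoxyphenyl]-5-{[(E)-1,2-dichloroethenyl]oxy}pentanal; 20 diethyl (diazomethyl)phosphonate
Product: 21 diethyl [(5R)-5-[2-(benzyloxy)-3,4-dimethoxyphenyl]-6-{[(E)-1,2-dichloroethenyl]oxy}-2-oxohexyl]phosphonate
Conditions: SnCl2 (10 mol %), CH2Cl2, rt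
Reagents that add atoms: diethyl (diazomethyl)phosphonate, CCOP(=O)(OCC)C=[N+]=[N-]
Why: Roskamp homologation: SnCl2 activates the unbranched aldehyde, the diazo phosphonate adds, and a 1,2-hydride shift with loss of N2 should give the β-keto phosphonate under nearly neutral conditions.

Step 11
Reactants: 21 diethyl [(5R)-5-[2-(benzyloxy)-3,4-dimethoxyphenyl]-6-{[(E)-1,2-dichloroethenyl]oxy}-2-oxohexyl]phosphonate
Product: 23 diethyl [(5R)-5-[2-(benzyloxy)-3,4-dimethoxyphenyl]-6-(ethynyloxy)-2-oxohexyl]phosphonate, via lithium alkynyl ether 22 (not isolated)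
Conditions: NaH (1.1 equiv), THF, 0 °C; n-BuLi (3.5 equiv), −78 °C; MeOH, then pH 7 buffer
Reagents that add atoms: none
Why: dichlorovinyl ether to alkynyl ether conversion: n-BuLi removes the vinylic hydrogen, chloride is lost, and Cl–Li exchange on the chloroalkyne gives acetylide 22, which is protonated on quench, while the keto phosphonate is shielded as the enolate formed beforehand with NaH.

Step 12
Reactants: 24 (2,4-dihydroxyphenyl)acetic acid; 2 benzyl bromide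
Product: 26 [2,4-bis(benzyloxy)phenyl]acetic acid, via tribenzylated benzyl ester 25 (not isolated)
Conditions: BnBr (3.3 equiv), K2CO3, DMF, 60 °C; then NaOH, MeOH/H2O, 60 °C; aq HCl
Reagents that add atoms: benzyl bromide, BrCc1ccccc1
Why: exhaustive Williamson O-benzylation followed by saponification of the benzyl ester in the same pot should leave only the two aryl benzyl ethers.

Step 13
Reactants: 26 [2,4-bis(benzyloxy)phenyl]acetic acid; 27 (S)-4-benzyl-1,3-oxazolidin-2-one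
Product: 29 (4S)-4-benzyl-3-{[2,4-bis(benzyloxy)phenyl]acetyl}-1,3-oxazolidin-2-one, via mixed pivalic anhydride 28 (not isolated)
Conditions: PivCl, Et3N, THF, −20 °C; then 27, LiCl, rt
Reagents that add atoms: (S)-4-benzyl-1,3-oxazolidin-2-one, O=C1N[C@@H](Cc2ccccc2)CO1
Why: mixed-anhydride N-acylation of the oxazolidinone, as in step 4.

Step 14
Reactants: 30 2-[4-(benzyloxy)phenyl]ethanol
Product: 31 [4-(benzyloxy)phenyl]acetaldehyde
Conditions: Dess–Martin periodinane, NaHCO3, CH2Cl2, 0 °C; used at once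
Reagents that add atoms: none
Why: Dess–Martin oxidation gives the arylacetaldehyde under non-enolising conditions, and immediate use limits self-condensation.

Step 15
Reactants: 29 (4S)-4-benzyl-3-{[2,4-bis(benzyloxy)phenyl]acetyl}-1,3-oxazolidin-2-one; 31 [4-(benzyloxy)phenyl]acetaldehyde
Product: 33 (4S)-4-benzyl-3-{(2S,3R)-4-[4-(benzyloxy)phenyl]-2-[2,4-bis(benzyloxy)phenyl]-3-hydroxybutanoyl}-1,3-oxazolidin-2-one, via Z-boron enolate 32 (not isolated)
Conditions: Bu2BOTf, iPr2NEt, CH2Cl2, −78 → 0 °C; then 31, −78 → 0 °C; pH 7 buffer, MeOH, H2O2, 0 °C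
Reagents that add atoms: none
Why: Evans syn-aldol: the Z-boron enolate should react through a closed Zimmerman–Traxler transition state on the face away from the auxiliary benzyl group, which sets both side-chain centres (2S,3R, aryl and hydroxyl syn).

Step 16
Reactants: 33 (4S)-4-benzyl-3-{(2S,3R)-4-[4-(benzyloxy)phenyl]-2-[2,4-bis(benzyloxy)phenyl]-3-hydroxybutanoyl}-1,3-oxazolidin-2-one; 34 tert-butyldimethylsilyl triflate
Product: 35 (4S)-4-benzyl-3-{(2S,3R)-4-[4-(benzyloxy)phenyl]-2-[2,4-bis(benzyloxy)phenyl]-3-[(tert-butyldimethylsilyl)oxy]butanoyl}-1,3-oxazolidin-2-one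
Conditions: 2,6-lutidine, CH2Cl2, −78 → 0 °C
Reagents that add atoms: tert-butyldimethylsilyl triflate, CC(C)(C)[Si](C)(C)OS(=O)(=O)C(F)(F)F
Why: silylation with the silyl triflate and a hindered pyridine protects the secondary hydroxyl without forming an alkoxide, so retro-aldol cleavage and epimerisation are excluded.

Step 17
Reactants: 35 (4S)-4-benzyl-3-{(2S,3R)-4-[4-(benzyloxy)phenyl]-2-[2,4-bis(benzyloxy)phenyl]-3-[(tert-butyldimethylsilyl)oxy]butanoyl}-1,3-oxazolidin-2-one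
Product: 36 (2R,3R)-4-[4-(benzyloxy)phenyl]-2-[2,4-bis(benzyloxy)phenyl]-3-[(tert-butyldimethylsilyl)oxy]butan-1-ol
Conditions: LiBH4, MeOH (1 equiv), THF, 0 °C
Reagents that add atoms: none
Why: reductive removal of the auxiliary with LiBH4 should give the primary alcohol without enolisation (the CIP label at C2 changes, the geometry does not).

Step 18
Reactants: 36 (2R,3R)-4-[4-(benzyloxy)phenyl]-2-[2,4-bis(benzyloxy)phenyl]-3-[(tert-butyldimethylsilyl)oxy]butan-1-ol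
Product: 37 (2S,3R)-4-[4-(benzyloxy)phenyl]-2-[2,4-bis(benzyloxy)phenyl]-3-[(tert-butyldimethylsilyl)oxy]butanal
Conditions: Dess–Martin periodinane, NaHCO3, CH2Cl2, 0 °C; used at once
Reagents that add atoms: none
Why: buffered Dess–Martin oxidation and immediate use should keep the configurationally labile α-aryl aldehyde intact.

Step 19
Reactants: 23 diethyl [(5R)-5-[2-(benzyloxy)-3,4-dimethoxyphenyl]-6-(ethynyloxy)-2-oxohexyl]phosphonate; 37 (2S,3R)-4-[4-(benzyloxy)phenyl]-2-[2,4-bis(benzyloxy)phenyl]-3-[(tert-butyldimethylsilyl)oxy]butanal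
Product: 38 (2R,6E,8S,9R)-2-[2-(benzyloxy)-3,4-dimethoxyphenyl]-10-[4-(benzyloxy)phenyl]-8-[2,4-bis(benzyloxy)phenyl]-9-[(tert-butyldimethylsilyl)oxy]-1-(ethynyloxy)dec-6-en-5-one
Conditions: Ba(OH)2 (activated, 0.8 equiv), THF/H2O 40:1, 0 °C → rt
Reagents that add atoms: none
Why: Horner–Wadsworth–Emmons olefination of the keto phosphonate should give the E-enone, the mild heterogeneous base being chosen to spare the α-aryl centre of 37, and the ethynyl ether is inert to base.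

Step 20
Reactants: 38 (2R,6E,8S,9R)-2-[2-(benzyloxy)-3,4-dimethoxyphenyl]-10-[4-(benzyloxy)phenyl]-8-[2,4-bis(benzyloxy)phenyl]-9-[(tert-butyldimethylsilyl)oxy]-1-(ethynyloxy)dec-6-en-5-one; 39 4-acetamidobenzenesulfonyl azide
Product: 41 (2R,6E,8S,9R)-2-[2-(benzyloxy)-3,4-dimethoxyphenyl]-10-[4-(benzyloxy)phenyl]-8-[2,4-bis(benzyloxy)phenyl]-9-[(tert-butyldimethylsilyl)oxy]-4-diazo-1-(ethynyloxy)dec-6-en-5-one, via trifluoroacetyl ketone 40 (not isolated)
Conditions: LiHMDS (1.1 equiv), THF, −78 °C; CF3CO2CH2CF3, −78 °C; pH 7 buffer; then 39 (1.2 equiv), Et3N, H2O, MeCN, 0 °C → rt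
Reagents that add atoms: 4-acetamidobenzenesulfonyl azide, CC(=O)Nc1ccc(cc1)S(=O)(=O)N=[N+]=[N-]
Why: detrifluoroacetylative diazo transfer: kinetic α'-deprotonation of the enone, C-trifluoroacetylation and diazo transfer with loss of the activating group should place the diazo group on C4, while a slight excess of an electron-rich sulfonyl azide at 0 °C and a non-acidic work-up protect the ethynyl ether.

Step 21
Reactants: 41 (2R,6E,8S,9R)-2-[2-(benzyloxy)-3,4-dimethoxyphenyl]-10-[4-(benzyloxy)phenyl]-8-[2,4-bis(benzyloxy)phenyl]-9-[(tert-butyldimethylsilyl)oxy]-4-diazo-1-(ethynyloxy)dec-6-en-5-one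
Product: 46 (3R)-3-[2-(benzyloxy)-3,4-dimethoxyphenyl]-6-{(1S,2R)-3-[4-(benzyloxy)phenyl]-1-[2,4-bis(benzyloxy)phenyl]-2-[(tert-butyldimethylsilyl)oxy]propyl}-3,4-dihydro-2H-chromen-7-ol, via vinylketene 42 (not isolated), via bicyclic cyclobutenone 43 (not isolated), via dienylketene 44 (not isolated), via cyclohexadienone 45 (not isolated)
Conditions: hν (λ > 300 nm, Pyrex), ClCH2CH2Cl (0.01 M), degassed, 20 °C; then 80 °C
Reagents that add atoms: none
Why: Proposed new method: light expels N2 from 41 and the alkenyl group shifts from the carbonyl carbon to the diazo carbon (photo-Wolff rearrangement, C4a–C5) to give vinylketene 42, whose C=C adds [2+2] to the tethered ethynyl ether (C7–C8 and C4a–C8a) to give 43; 4π electrocyclic opening to dienylketene 44, 6π electrocyclisation (C6–C7) to 45 and tautomerisation should deliver phenol 46. The closest known reaction type is the Danheiser benzannulation of α'-diazo enones with alkoxy and siloxy alkynes, which is established only between two separate molecules. The pyran ring closes in the [2+2] step by 6-exo-dig attack of the ketene α-carbon C4a on the oxygen-bearing alkyne carbon C8a through the C4–C3–C2–O1 tether, and ring A closes by thermal disrotatory 6π electrocyclisation of the dienylketene, in which the pyran ring holds C5 and C8 cis across C4a=C8a. No stereocentre is formed and the three existing ones are spectators under neutral conditions. The regiochemistry needed (O on C8a, H on C8, free OH on C7) follows from ketene/ynol ether polarity (ketene carbonyl carbon to the nucleophilic terminal alkyne carbon), which the tether reinforces; the competitors are 1,2-hydride shift of a free carbene and intermolecular ketene capture, which dilution, exclusion of nucleophiles and irradiation above 300 nm (where only the diazo enone absorbs) should suppress.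

Step 22
Reactants: 46 (3R)-3-[2-(benzyloxy)-3,4-dimethoxyphenyl]-6-{(1S,2R)-3-[4-(benzyloxy)phenyl]-1-[2,4-bis(benzyloxy)phenyl]-2-[(tert-butyldimethylsilyl)oxy]propyl}-3,4-dihydro-2H-chromen-7-ol
Product: 47 (3R)-3-[2-(benzyloxy)-3,4-dimethoxyphenyl]-6-{(1S,2R)-3-[4-(benzyloxy)phenyl]-1-[2,4-bis(benzyloxy)phenyl]-2-hydroxypropyl}-3,4-dihydro-2H-chromen-7-ol
Conditions: TBAF, THF, rt → 45 °C; aq NH4Cl
Reagents that add atoms: none
Why: fluoride-mediated desilylation should free the hindered secondary alcohol without affecting the benzyl ethers.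

Step 23
Reactants: 47 (3R)-3-[2-(benzyloxy)-3,4-dimethoxyphenyl]-6-{(1S,2R)-3-[4-(benzyloxy)phenyl]-1-[2,4-bis(benzyloxy)phenyl]-2-hydroxypropyl}-3,4-dihydro-2H-chromen-7-ol
Product: 48 (3R)-6-[(1R,2R)-1-(2,4-dihydroxyphenyl)-2-hydroxy-3-(4-hydroxyphenyl)propyl]-3-(2-hydroxy-3,4-dimethoxyphenyl)-3,4-dihydro-2H-chromen-7-ol
Conditions: H2 (1 atm), 10% Pd/C, EtOAc/MeOH, rt
Reagents that add atoms: none
Why: catalytic hydrogenolysis should cleave the four aryl benzyl ethers, with no other reducible or hydrogenolysable group present (the side-chain C1 label becomes R by a CIP priority change only).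

**Compound list**

1 | 2-hydroxy-3,4-dimethoxybenzaldehyde | COc1ccc(C=O)c(O)c1OC | starting material
2 | benzyl bromide | BrCc1ccccc1 | starting material
3 | 2-(benzyloxy)-3,4-dimethoxybenzaldehyde | COc1ccc(C=O)c(OCc2ccccc2)c1OC | intermediate
4 | p-toluenesulfonylmethyl isocyanide (TosMIC) | Cc1ccc(cc1)S(=O)(=O)C[N+]#[C-] | starting material
5 | N-{2-[2-(benzyloxy)-3,4-dimethoxyphenyl]-1-tosylethenyl}formamide (not isolated) | O=CNC(=Cc1ccc(OC)c(OC)c1OCc1ccccc1)S(=O)(=O)c1ccc(C)cc1 | intermediate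
6 | 2-[2-(benzyloxy)-3,4-dimethoxyphenyl]acetonitrile | COc1ccc(CC#N)c(OCc2ccccc2)c1OC | intermediate
7 | 2-[2-(benzyloxy)-3,4-dimethoxyphenyl]acetic acid | COc1ccc(CC(=O)O)c(OCc2ccccc2)c1OC | intermediate
8 | (R)-4-benzyl-1,3-oxazolidin-2-one | O=C1N[C@H](Cc2ccccc2)CO1 | starting material
9 | mixed anhydride of 7 with pivalic acid (not isolated) | COc1ccc(CC(=O)OC(=O)C(C)(C)C)c(OCc2ccccc2)c1OC | intermediate
10 | (4R)-4-benzyl-3-{[2-(benzyloxy)-3,4-dimethoxyphenyl]acetyl}-1,3-oxazolidin-2-one | COc1ccc(CC(=O)N2C(=O)OC[C@H]2Cc2ccccc2)c(OCc2ccccc2)c1OC | intermediate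
11 | allyl iodide | C=CCI | starting material
12 | sodium (Z)-enolate of 10 (not isolated) | [Na+].[O-]/C(=C\c1ccc(OC)c(OC)c1OCc1ccccc1)N1C(=O)OC[C@H]1Cc1ccccc1 | intermediate
13 | (4R)-4-benzyl-3-{(2R)-2-[2-(benzyloxy)-3,4-dimethoxyphenyl]pent-4-enoyl}-1,3-oxazolidin-2-one | C=CC[C@H](c1ccc(OC)c(OC)c1OCc1ccccc1)C(=O)N1C(=O)OC[C@H]1Cc1ccccc1 | intermediate
14 | (2R)-2-[2-(benzyloxy)-3,4-dimethoxyphenyl]pent-4-en-1-ol | C=CC[C@H](c1ccc(OC)c(OC)c1OCc1ccccc1)CO | intermediate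
15 | trichloroethylene | ClC=C(Cl)Cl | starting material
16 | 2-(benzyloxy)-1-[(2R)-1-{[(E)-1,2-dichloroethenyl]oxy}pent-4-en-2-yl]-3,4-dimethoxybenzene | Cl/C=C(/Cl)OC[C@@H](c1ccc(OC)c(OC)c1OCc1ccccc1)CC=C | intermediate
17 | B-alkyl-9-borabicyclo[3.3.1]nonane adduct of 16, boron on the terminal carbon (not isolated) | Cl/C=C(/Cl)OC[C@@H](c1ccc(OC)c(OC)c1OCc1ccccc1)CCCB1C2CCCC1CCC2 | intermediate
18 | (4R)-4-[2-(benzyloxy)-3,4-dimethoxyphenyl]-5-{[(E)-1,2-dichloroethenyl]oxy}pentan-1-ol | Cl/C=C(/Cl)OC[C@@H](c1ccc(OC)c(OC)c1OCc1ccccc1)CCCO | intermediate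
19 | (4R)-4-[2-(benzyloxy)-3,4-dimethoxyphenyl]-5-{[(E)-1,2-dichloroethenyl]oxy}pentanal | Cl/C=C(/Cl)OC[C@@H](c1ccc(OC)c(OC)c1OCc1ccccc1)CCC=O | intermediate
20 | diethyl (diazomethyl)phosphonate | CCOP(=O)(OCC)C=[N+]=[N-] | starting material
21 | diethyl [(5R)-5-[2-(benzyloxy)-3,4-dimethoxyphenyl]-6-{[(E)-1,2-dichloroethenyl]oxy}-2-oxohexyl]phosphonate | Cl/C=C(/Cl)OC[C@@H](c1ccc(OC)c(OC)c1OCc1ccccc1)CCC(=O)CP(=O)(OCC)OCC | intermediate
22 | lithium acetylide of the ethynyl ether, keto phosphonate as sodium enolate (not isolated) | [Na+].[Li]C#COC[C@@H](c1ccc(OC)c(OC)c1OCc1ccccc1)CCC([O-])=CP(=O)(OCC)OCC | intermediate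
23 | diethyl [(5R)-5-[2-(benzyloxy)-3,4-dimethoxyphenyl]-6-(ethynyloxy)-2-oxohexyl]phosphonate | C#COC[C@@H](c1ccc(OC)c(OC)c1OCc1ccccc1)CCC(=O)CP(=O)(OCC)OCC | intermediate
24 | (2,4-dihydroxyphenyl)acetic acid | OC(=O)Cc1ccc(O)cc1O | starting material
25 | benzyl [2,4-bis(benzyloxy)phenyl]acetate (not isolated) | O=C(Cc1ccc(OCc2ccccc2)cc1OCc1ccccc1)OCc1ccccc1 | intermediate
26 | [2,4-bis(benzyloxy)phenyl]acetic acid | OC(=O)Cc1ccc(OCc2ccccc2)cc1OCc1ccccc1 | intermediate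
27 | (S)-4-benzyl-1,3-oxazolidin-2-one | O=C1N[C@@H](Cc2ccccc2)CO1 | starting material
28 | mixed anhydride of 26 with pivalic acid (not isolated) | CC(C)(C)C(=O)OC(=O)Cc1ccc(OCc2ccccc2)cc1OCc1ccccc1 | intermediate
29 | (4S)-4-benzyl-3-{[2,4-bis(benzyloxy)phenyl]acetyl}-1,3-oxazolidin-2-one | O=C(Cc1ccc(OCc2ccccc2)cc1OCc1ccccc1)N1C(=O)OC[C@@H]1Cc1ccccc1 | intermediate
30 | 2-[4-(benzyloxy)phenyl]ethanol | OCCc1ccc(OCc2ccccc2)cc1 | starting material
31 | [4-(benzyloxy)phenyl]acetaldehyde | O=CCc1ccc(OCc2ccccc2)cc1 | intermediate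
32 | (Z)-dibutylboron enolate of 29 (not isolated) | CCCCB(CCCC)O/C(=C\c1ccc(OCc2ccccc2)cc1OCc1ccccc1)N1C(=O)OC[C@@H]1Cc1ccccc1 | intermediate
33 | (4S)-4-benzyl-3-{(2S,3R)-4-[4-(benzyloxy)phenyl]-2-[2,4-bis(benzyloxy)phenyl]-3-hydroxybutanoyl}-1,3-oxazolidin-2-one | O=C([C@@H](c1ccc(OCc2ccccc2)cc1OCc1ccccc1)[C@H](O)Cc1ccc(OCc2ccccc2)cc1)N1C(=O)OC[C@@H]1Cc1ccccc1 | intermediate
34 | tert-butyldimethylsilyl triflate | CC(C)(C)[Si](C)(C)OS(=O)(=O)C(F)(F)F | starting material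
35 | (4S)-4-benzyl-3-{(2S,3R)-4-[4-(benzyloxy)phenyl]-2-[2,4-bis(benzyloxy)phenyl]-3-[(tert-butyldimethylsilyl)oxy]butanoyl}-1,3-oxazolidin-2-one | O=C([C@@H](c1ccc(OCc2ccccc2)cc1OCc1ccccc1)[C@H](O[Si](C)(C)C(C)(C)C)Cc1ccc(OCc2ccccc2)cc1)N1C(=O)OC[C@@H]1Cc1ccccc1 | intermediate
36 | (2R,3R)-4-[4-(benzyloxy)phenyl]-2-[2,4-bis(benzyloxy)phenyl]-3-[(tert-butyldimethylsilyl)oxy]butan-1-ol | OC[C@@H](c1ccc(OCc2ccccc2)cc1OCc1ccccc1)[C@H](O[Si](C)(C)C(C)(C)C)Cc1ccc(OCc2ccccc2)cc1 | intermediate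
37 | (2S,3R)-4-[4-(benzyloxy)phenyl]-2-[2,4-bis(benzyloxy)phenyl]-3-[(tert-butyldimethylsilyl)oxy]butanal | O=C[C@@H](c1ccc(OCc2ccccc2)cc1OCc1ccccc1)[C@H](O[Si](C)(C)C(C)(C)C)Cc1ccc(OCc2ccccc2)cc1 | intermediate
38 | (2R,6E,8S,9R)-2-[2-(benzyloxy)-3,4-dimethoxyphenyl]-10-[4-(benzyloxy)phenyl]-8-[2,4-bis(benzyloxy)phenyl]-9-[(tert-butyldimethylsilyl)oxy]-1-(ethynyloxy)dec-6-en-5-one | C#COC[C@@H](c1ccc(OC)c(OC)c1OCc1ccccc1)CCC(=O)/C=C/[C@@H](c1ccc(OCc2ccccc2)cc1OCc1ccccc1)[C@H](O[Si](C)(C)C(C)(C)C)Cc1ccc(OCc2ccccc2)cc1 | intermediate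
39 | 4-acetamidobenzenesulfonyl azide | CC(=O)Nc1ccc(cc1)S(=O)(=O)N=[N+]=[N-] | starting material
40 | 4-(trifluoroacetyl) derivative of 38, C4 epimers and enol (not isolated) | C#COC[C@@H](c1ccc(OC)c(OC)c1OCc1ccccc1)CC(C(=O)C(F)(F)F)C(=O)/C=C/[C@@H](c1ccc(OCc2ccccc2)cc1OCc1ccccc1)[C@H](O[Si](C)(C)C(C)(C)C)Cc1ccc(OCc2ccccc2)cc1 | intermediate
41 | (2R,6E,8S,9R)-2-[2-(benzyloxy)-3,4-dimethoxyphenyl]-10-[4-(benzyloxy)phenyl]-8-[2,4-bis(benzyloxy)phenyl]-9-[(tert-butyldimethylsilyl)oxy]-4-diazo-1-(ethynyloxy)dec-6-en-5-one | C#COC[C@@H](c1ccc(OC)c(OC)c1OCc1ccccc1)CC(=[N+]=[N-])C(=O)/C=C/[C@@H](c1ccc(OCc2ccccc2)cc1OCc1ccccc1)[C@H](O[Si](C)(C)C(C)(C)C)Cc1ccc(OCc2ccccc2)cc1 | intermediate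
42 | vinylketene: the ketene carbon bears the (2R)-2-aryl-3-(ethynyloxy)propyl chain and the E-alkenyl side chain (not isolated) | C#COC[C@@H](c1ccc(OC)c(OC)c1OCc1ccccc1)CC(=C=O)/C=C/[C@@H](c1ccc(OCc2ccccc2)cc1OCc1ccccc1)[C@H](O[Si](C)(C)C(C)(C)C)Cc1ccc(OCc2ccccc2)cc1 | intermediate
43 | (4R)-4-aryl-6-[(E)-alkenyl]-2-oxabicyclo[4.2.0]oct-1(8)-en-7-one, C6 epimers (not isolated) | O=C1C=C2OC[C@@H](c3ccc(OC)c(OC)c3OCc3ccccc3)CC12/C=C/[C@@H](c1ccc(OCc2ccccc2)cc1OCc1ccccc1)[C@H](O[Si](C)(C)C(C)(C)C)Cc1ccc(OCc2ccccc2)cc1 | intermediate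
44 | dienylketene: 2-[(5R)-3-[(E)-alkenyl]-5-aryl-5,6-dihydro-4H-pyran-2-yl]ethenone (not isolated) | O=C=CC1=C(/C=C/[C@@H](c2ccc(OCc3ccccc3)cc2OCc2ccccc2)[C@H](O[Si](C)(C)C(C)(C)C)Cc2ccc(OCc3ccccc3)cc2)C[C@H](c2ccc(OC)c(OC)c2OCc2ccccc2)CO1 | intermediate
45 | (3R)-3-aryl-6-(side chain)-3,4-dihydro-2H-chromen-7(6H)-one, keto tautomer of 46 (not isolated) | O=C1C=C2OC[C@@H](c3ccc(OC)c(OC)c3OCc3ccccc3)CC2=CC1[C@@H](c1ccc(OCc2ccccc2)cc1OCc1ccccc1)[C@H](O[Si](C)(C)C(C)(C)C)Cc1ccc(OCc2ccccc2)cc1 | intermediate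
46 | (3R)-3-[2-(benzyloxy)-3,4-dimethoxyphenyl]-6-{(1S,2R)-3-[4-(benzyloxy)phenyl]-1-[2,4-bis(benzyloxy)phenyl]-2-[(tert-butyldimethylsilyl)oxy]propyl}-3,4-dihydro-2H-chromen-7-ol | COc1ccc([C@@H]2COc3cc(O)c([C@@H](c4ccc(OCc5ccccc5)cc4OCc4ccccc4)[C@H](O[Si](C)(C)C(C)(C)C)Cc4ccc(OCc5ccccc5)cc4)cc3C2)c(OCc2ccccc2)c1OC | intermediate
47 | (3R)-3-[2-(benzyloxy)-3,4-dimethoxyphenyl]-6-{(1S,2R)-3-[4-(benzyloxy)phenyl]-1-[2,4-bis(benzyloxy)phenyl]-2-hydroxypropyl}-3,4-dihydro-2H-chromen-7-ol | COc1ccc([C@@H]2COc3cc(O)c([C@@H](c4ccc(OCc5ccccc5)cc4OCc4ccccc4)[C@H](O)Cc4ccc(OCc5ccccc5)cc4)cc3C2)c(OCc2ccccc2)c1OC | intermediate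
48 | (3R)-6-[(1R,2R)-1-(2,4-dihydroxyphenyl)-2-hydroxy-3-(4-hydroxyphenyl)propyl]-3-(2-hydroxy-3,4-dimethoxyphenyl)-3,4-dihydro-2H-chromen-7-ol | COc1ccc([C@@H]2COc3cc(O)c([C@@H](c4ccc(O)cc4O)[C@H](O)Cc4ccc(O)cc4)cc3C2)c(O)c1OC | target

**Step count and risks**

Total: 23 steps. Longest linear sequence: 16 steps (steps 1–11, then 19–23).

Steps most likely to fail:

1. Step 21 (Proposed new method). The excited diazo enone may lose nitrogen to a free carbene that undergoes 1,2-hydride shift from C4 instead of Wolff rearrangement, or the vinylketene may be captured intermolecularly or by traces of water before it reaches the tethered alkyne. Fallback with known chemistry, setting out from 14 and coming back at 47: the ring A construction is kept but run in its established intermolecular form, and the pyran is closed afterwards.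
   - Alcohol 14 is silylated (TBSCl, imidazole) to the silyl ether F1.
   - Hydroboration–oxidation gives the alcohol F2, Dess–Martin oxidation the aldehyde F3, and the Roskamp reaction with 20 the keto phosphonate F4.
   - HWE olefination with 37 gives the enone F5, and detrifluoroacetylative diazo transfer gives the diazo enone F6.
   - Irradiation of F6 with (triisopropylsilyloxy)acetylene (intermolecular Danheiser benzannulation) gives the resorcinol monosilyl ether F7.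
   - TBAF removes the three silyl groups to give the diphenol diol F8.
   - Mitsunobu cyclisation (PPh3, DIAD) of the C8a phenol onto the primary alcohol closes the pyran and gives 47.

2. Step 20. The sulfonyl azide may undergo cycloaddition with the electron-rich ethynyl ether, and LiHMDS may deprotonate the alkyne C–H or the γ-position C8–H, which would erode that centre. Fallback, setting out from 21 and coming back at 41: the alkyne is carried capped.
   - The acetylide formed from 21 (NaH; n-BuLi) is quenched with Et3SiCl instead of a proton source to give the C-silylated ynol ether keto phosphonate F9.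
   - HWE with 37 gives the silyl-capped enone F10.
   - Diazo transfer, now without an acidic or exposed alkyne, gives the silyl-capped diazo enone F11.
   - Buffered TBAF/AcOH at −20 °C removes the alkynyl silyl group and gives 41.

3. Step 19. Epimerisation of the α-aryl aldehyde carbon or β-elimination of the silyloxy group may occur under the basic olefination conditions. Fallback, setting out from 37 and 18 and coming back at 38: the enone is assembled by forming the C5–C(=O) bond under non-basic conditions.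
   - Takai iodo-olefination of 37 (CrCl2, CHI3) gives the E-vinyl iodide F12.
   - Alcohol 18 is converted with n-BuLi into the ethynyl ether alcohol F13 and oxidised (TPAP, NMO) to the ethynyl ether aldehyde F14.
   - Nozaki–Hiyama–Kishi coupling of F12 with F14 (CrCl2, cat. NiCl2) gives the allylic alcohol F15.
   - MnO2 oxidation gives 38.

Further compounds
F1 | step 21 | tert-butyldimethylsilyl ether of 14 | C=CC[C@H](c1ccc(OC)c(OC)c1OCc1ccccc1)CO[Si](C)(C)C(C)(C)C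
F2 | step 21 | (4R)-4-[2-(benzyloxy)-3,4-dimethoxyphenyl]-5-[(tert-butyldimethylsilyl)oxy]pentan-1-ol | OCCC[C@H](c1ccc(OC)c(OC)c1OCc1ccccc1)CO[Si](C)(C)C(C)(C)C
F3 | step 21 | (4R)-4-[2-(benzyloxy)-3,4-dimethoxyphenyl]-5-[(tert-butyldimethylsilyl)oxy]pentanal | O=CCC[C@H](c1ccc(OC)c(OC)c1OCc1ccccc1)CO[Si](C)(C)C(C)(C)C
F4 | step 21 | diethyl [(5R)-5-[2-(benzyloxy)-3,4-dimethoxyphenyl]-6-[(tert-butyldimethylsilyl)oxy]-2-oxohexyl]phosphonate | CCOP(=O)(OCC)CC(=O)CC[C@H](c1ccc(OC)c(OC)c1OCc1ccccc1)CO[Si](C)(C)C(C)(C)C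
F5 | step 21 | analogue of 38 with a 1-[(tert-butyldimethylsilyl)oxy] group in place of ethynyloxy | CC(C)(C)[Si](C)(C)OC[C@@H](c1ccc(OC)c(OC)c1OCc1ccccc1)CCC(=O)/C=C/[C@@H](c1ccc(OCc2ccccc2)cc1OCc1ccccc1)[C@H](O[Si](C)(C)C(C)(C)C)Cc1ccc(OCc2ccccc2)cc1
F6 | step 21 | analogue of 41 with a 1-[(tert-butyldimethylsilyl)oxy] group in place of ethynyloxy | CC(C)(C)[Si](C)(C)OC[C@@H](c1ccc(OC)c(OC)c1OCc1ccccc1)CC(=[N+]=[N-])C(=O)/C=C/[C@@H](c1ccc(OCc2ccccc2)cc1OCc1ccccc1)[C@H](O[Si](C)(C)C(C)(C)C)Cc1ccc(OCc2ccccc2)cc1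
F7 | step 21 | open-chain resorcinol: 5-(triisopropylsilyloxy)phenol carrying the silylated side chain at C2 and the (2R)-2-aryl-3-(silyloxy)propyl group at C4 | CC(C)[Si](C(C)C)(C(C)C)Oc1cc(O)c([C@@H](c2ccc(OCc3ccccc3)cc2OCc2ccccc2)[C@H](O[Si](C)(C)C(C)(C)C)Cc2ccc(OCc3ccccc3)cc2)cc1C[C@H](c1ccc(OC)c(OC)c1OCc1ccccc1)CO[Si](C)(C)C(C)(C)C
F8 | step 21 | fully desilylated diphenol diol (seco-47) | Oc1cc(O)c([C@@H](c2ccc(OCc3ccccc3)cc2OCc2ccccc2)[C@H](O)Cc2ccc(OCc3ccccc3)cc2)cc1C[C@H](c1ccc(OC)c(OC)c1OCc1ccccc1)CO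
F9 | step 20 | diethyl [(5R)-5-[2-(benzyloxy)-3,4-dimethoxyphenyl]-2-oxo-6-{[(triethylsilyl)ethynyl]oxy}hexyl]phosphonate | CC[Si](CC)(CC)C#COC[C@@H](c1ccc(OC)c(OC)c1OCc1ccccc1)CCC(=O)CP(=O)(OCC)OCC
F10 | step 20 | analogue of 38 with a triethylsilyl group on the alkyne terminus | CC[Si](CC)(CC)C#COC[C@@H](c1ccc(OC)c(OC)c1OCc1ccccc1)CCC(=O)/C=C/[C@@H](c1ccc(OCc2ccccc2)cc1OCc1ccccc1)[C@H](O[Si](C)(C)C(C)(C)C)Cc1ccc(OCc2ccccc2)cc1
F11 | step 20 | analogue of 41 with a triethylsilyl group on the alkyne terminus | CC[Si](CC)(CC)C#COC[C@@H](c1ccc(OC)c(OC)c1OCc1ccccc1)CC(=[N+]=[N-])C(=O)/C=C/[C@@H](c1ccc(OCc2ccccc2)cc1OCc1ccccc1)[C@H](O[Si](C)(C)C(C)(C)C)Cc1ccc(OCc2ccccc2)cc1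
F12 | step 19 | E-vinyl iodide from 37 (CHO replaced by CH=CHI) | I/C=C/[C@@H](c1ccc(OCc2ccccc2)cc1OCc1ccccc1)[C@H](O[Si](C)(C)C(C)(C)C)Cc1ccc(OCc2ccccc2)cc1
F13 | step 19 | (4R)-4-[2-(benzyloxy)-3,4-dimethoxyphenyl]-5-(ethynyloxy)pentan-1-ol | C#COC[C@@H](c1ccc(OC)c(OC)c1OCc1ccccc1)CCCO
F14 | step 19 | (4R)-4-[2-(benzyloxy)-3,4-dimethoxyphenyl]-5-(ethynyloxy)pentanal | C#COC[C@@H](c1ccc(OC)c(OC)c1OCc1ccccc1)CCC=O
F15 | step 19 | allylic alcohol corresponding to 38 (C5 carbinol, both epimers) | C#COC[C@@H](c1ccc(OC)c(OC)c1OCc1ccccc1)CCC(O)/C=C/[C@@H](c1ccc(OCc2ccccc2)cc1OCc1ccccc1)[C@H](O[Si](C)(C)C(C)(C)C)Cc1ccc(OCc2ccccc2)cc1
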